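**Retrosynthetic overview**

1. Target ⇐ acylation of the 6‑OH of the epoxy diol ⇐ hydroxyl‑directed epoxidation (oxirane closed last) ⇐ hydroxyl‑directed 1,3‑anti reduction of a trans‑fused β‑hydroxy ketone.
2. β‑Hydroxy ketone ⇐ silylene‑bridged enol ether of the hydroazulene ⇐ [3,3] rearrangement of a siloxy cis‑divinylcyclopropane, made by CH2 transfer to a cyclic silyl dienol ether. The dioxasiline, the cyclopropane and the seven‑membered ring close in one flask, and the quaternary C1 is set there.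
3. Dienol ether precursor ⇐ cyclopentenyl β,γ‑unsaturated ketone ⇐ crotyl addition and oxidation of a cyclopentene carbaldehyde.
4. Cyclopentene carbaldehyde ⇐ ozonolysis and intramolecular aldol condensation of (S)‑terpinen‑4‑ol, which supplies the isopropyl carbinol stereocentre.
5. Ring order: cyclopentene → dioxasiline + cyclopropane → cycloheptadiene (cyclopropane consumed) → oxirane.

Assumption: (S)‑(+)‑terpinen‑4‑ol of high ee is bought; bicyclic compounds use daucane numbering (C1 = CH3‑bearing ring‑fusion carbon, C4 = isopropyl carbinol, C5 = ring‑fusion CH, C6 = ester carbon, C8/C9 = epoxide carbons; β = face of C1‑CH3 and C4‑OH, α = face of H‑5, C4‑iPr, C6‑O and the epoxide O).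

**Route**

Step 1
Reactants: 1 (S)‑(+)‑terpinen‑4‑ol
Product: 3 (5R)‑5‑hydroxy‑2‑methyl‑5‑(propan‑2‑yl)cyclopent‑1‑ene‑1‑carbaldehyde, via keto aldehyde 2 (not isolated)
Conditions: O3, CH2Cl2–MeOH, −78 °C; Me2S, → rt; then piperidine (cat.), AcOH (cat.), PhH, 60 °C
Reagents that add atoms: ozone [O-][O+]=O
Why: Ozonolysis cleaves the only C=C to keto aldehyde 2, whose aldehyde enamine closes 5‑exo onto the methyl ketone and dehydrates (amine/acid‑catalysed intramolecular aldol condensation); the carbinol stereocentre of 1 is untouched and becomes C4 of the target.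

Step 2
Reactants: 3; 4 but‑2‑en‑1‑ylmagnesium chloride (crotylmagnesium chloride)
Product: 5 (1R)‑2‑(1‑hydroxy‑2‑methylbut‑3‑en‑1‑yl)‑3‑methyl‑1‑(propan‑2‑yl)cyclopent‑2‑en‑1‑ol (mixture of side‑chain diastereomers)
Conditions: 4 (2.5 equiv), THF, −78 → 0 °C; aq NH4Cl
Reagents that add atoms: but‑2‑en‑1‑ylmagnesium chloride C/C=C/C[Mg]Cl
Why: Allylic Grignard 1,2‑addition through the cyclic SE2′ transition state gives the branched homoallylic alcohol after the first equivalent deprotonates the tertiary OH; the two new stereocentres are unimportant because both become sp2 in steps 3 and 4.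

Step 3
Reactants: 5
Product: 6 1‑[(5R)‑5‑hydroxy‑2‑methyl‑5‑(propan‑2‑yl)cyclopent‑1‑en‑1‑yl]‑2‑methylbut‑3‑en‑1‑one (both C2 epimers)
Conditions: Dess–Martin periodinane, NaHCO3, CH2Cl2, 0 °C → rt
Reagents that add atoms: none
Why: Dess–Martin oxidation converts only the secondary alcohol to the ketone under buffered conditions that leave the tertiary alcohol and the β,γ‑alkene in place.

Step 4
Reactants: 6; 7 dichlorodi(propan‑2‑yl)silane; 8 diiodomethane
Product: 11 (1R,4R)‑4,6‑O‑[di(propan‑2‑yl)silanediyl]dauca‑5,8‑diene‑4,6‑diol, via cyclic silyl dienol ether 9 (not isolated), via siloxy divinylcyclopropane 10 (not isolated)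
Conditions: LiHMDS (2.1 equiv), PhMe, −78 °C; iPr2SiCl2, −78 → 0 °C; then Et2Zn, CH2I2, 0 °C → rt; then 90 °C
Reagents that add atoms: dichlorodi(propan‑2‑yl)silane CC(C)[Si](Cl)(Cl)C(C)C; diiodomethane ICI
Why: Proposed new method: the alkoxide/dienolate dianion of 6 is tied into a six‑membered dioxasiline (9), the Furukawa (Simmons–Smith) carbenoid cyclopropanates the electron‑rich siloxy C=C on the face anti to the C4 isopropyl group (10), and the cis‑divinylcyclopropane then undergoes the boat [3,3] (Cope) rearrangement, which forms the C1–C10 bond on the isopropyl face and so leaves the C1 methyl cis to the C4 oxygen (1R); the closest known reactions are Simmons–Smith cyclopropanation of 2‑siloxy‑1,3‑dienes and the thermal rearrangement of 2‑siloxy‑cis‑1,2‑divinylcyclopropanes to cyclohepta‑1,4‑dienyl silyl ethers.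

Step 5
Reactants: 11
Product: 12 (1R,4R,5R)‑4‑hydroxydauc‑8‑en‑6‑one
Conditions: HF·pyridine, pyridine–THF, 0 °C → rt; then Et3N (cat.), MeOH, rt
Reagents that add atoms: none
Why: Fluoride desilylation frees the enol, which ketonises and equilibrates at C5 to the trans‑fused β‑hydroxy ketone, expected to be the more stable epimer because the C6 carbonyl is then anti to the isopropyl group and hydrogen‑bonded to the cis tertiary OH.

Step 6
Reactants: 12
Product: 13 (1R,4R,5S,6S)‑dauc‑8‑ene‑4,6‑diol (jaeschkeanadiol)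
Conditions: Me4NBH(OAc)3, MeCN–AcOH, −20 °C
Reagents that add atoms: none
Why: Evans–Saksena hydroxyl‑directed reduction, in which the C4 alkoxy(diacetoxy)borohydride delivers hydride intramolecularly to the β‑face of the C6 ketone and gives the 1,3‑anti diol with 6α‑OH (6S).

Step 7
Reactants: 13
Product: 14 (1R,4R,5S,6S,8R,9S)‑8,9‑epoxydaucane‑4,6‑diol
Conditions: VO(acac)2 (5 mol %), t‑BuOOH, CH2Cl2, 0 °C → rt
Reagents that add atoms: tert‑butyl hydroperoxide CC(C)(C)OO
Why: Vanadium‑catalysed hydroxyl‑directed epoxidation, in which the homoallylic 6α‑OH binds the vanadium peroxide and delivers oxygen to the α‑face of C8=C9 (8R,9S), the face that is also anti to the angular methyl.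

Step 8
Reactants: 14; 15 4‑methoxybenzoyl chloride
Product: 16 (1R,4R,5S,6S,8R,9S)‑8,9‑epoxy‑4‑hydroxydaucan‑6‑yl 4‑methoxybenzoate (target)
Conditions: 15, Et3N, DMAP (cat.), CH2Cl2, rt
Reagents that add atoms: 4‑methoxybenzoyl chloride COc1ccc(C(Cl)=O)cc1
Why: DMAP‑catalysed acyl transfer esterifies the secondary 6‑OH only, because the tertiary 4‑OH is too hindered, and the basic conditions leave the epoxide intact.

**Compound list**

1 | (S)‑(+)‑terpinen‑4‑ol, (1S)‑4‑methyl‑1‑(propan‑2‑yl)cyclohex‑3‑en‑1‑ol | CC1=CC[C@](O)(C(C)C)CC1 | starting material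
2 | (3S)‑3‑hydroxy‑6‑oxo‑3‑(propan‑2‑yl)heptanal | O=CC[C@](O)(C(C)C)CCC(C)=O | intermediate
3 | (5R)‑5‑hydroxy‑2‑methyl‑5‑(propan‑2‑yl)cyclopent‑1‑ene‑1‑carbaldehyde | O=CC1=C(C)CC[C@@]1(O)C(C)C | intermediate
4 | but‑2‑en‑1‑ylmagnesium chloride | C/C=C/C[Mg]Cl | starting material
5 | (1R)‑2‑(1‑hydroxy‑2‑methylbut‑3‑en‑1‑yl)‑3‑methyl‑1‑(propan‑2‑yl)cyclopent‑2‑en‑1‑ol, diastereomer mixture | C=CC(C)C(O)C1=C(C)CC[C@@]1(O)C(C)C | intermediate
6 | 1‑[(5R)‑5‑hydroxy‑2‑methyl‑5‑(propan‑2‑yl)cyclopent‑1‑en‑1‑yl]‑2‑methylbut‑3‑en‑1‑one, C2 epimers | C=CC(C)C(=O)C1=C(C)CC[C@@]1(O)C(C)C | intermediate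
7 | dichlorodi(propan‑2‑yl)silane | CC(C)[Si](Cl)(Cl)C(C)C | starting material
8 | diiodomethane | ICI | starting material
9 | (4E,7aR)‑4‑(but‑3‑en‑2‑ylidene)‑5‑methyl‑2,2,7a‑tri(propan‑2‑yl)‑4,6,7,7a‑tetrahydrocyclopenta[d][1,3,2]dioxasiline | C=C/C(C)=C1/O[Si](C(C)C)(C(C)C)O[C@@]2(C(C)C)CCC(C)=C12 | intermediate
10 | spiro cyclopropane of 9 at C6: CH2 anti to the isopropyl group, vinyl cis to the cyclopentenyl carbon (4R,6S,8R in daucane numbering) | C=C[C@@]1(C)C[C@]12O[Si](C(C)C)(C(C)C)O[C@@]3(C(C)C)CCC(C)=C23 | intermediate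
11 | (1R,4R)‑4,6‑O‑[di(propan‑2‑yl)silanediyl]dauca‑5,8‑diene‑4,6‑diol | CC1=CC[C@@]2(C)CC[C@]3(C(C)C)O[Si](C(C)C)(C(C)C)OC(C1)=C23 | intermediate
12 | (1R,4R,5R)‑4‑hydroxydauc‑8‑en‑6‑one, (3R,3aR,8aR)‑3‑hydroxy‑6,8a‑dimethyl‑3‑(propan‑2‑yl)‑2,3,3a,5,8,8a‑hexahydroazulen‑4(1H)‑one | O=C1CC(C)=CC[C@@]2(C)CC[C@@](O)(C(C)C)[C@H]12 | intermediate
13 | jaeschkeanadiol, (1R,4R,5S,6S)‑dauc‑8‑ene‑4,6‑diol | O[C@H]1CC(C)=CC[C@@]2(C)CC[C@@](O)(C(C)C)[C@H]12 | intermediate
14 | (1R,4R,5S,6S,8R,9S)‑8,9‑epoxydaucane‑4,6‑diol | O[C@H]1C[C@@]2(C)O[C@H]2C[C@@]2(C)CC[C@@](O)(C(C)C)[C@H]12 | intermediate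
15 | 4‑methoxybenzoyl chloride | COc1ccc(C(Cl)=O)cc1 | starting material
16 | (1R,4R,5S,6S,8R,9S)‑8,9‑epoxy‑4‑hydroxydaucan‑6‑yl 4‑methoxybenzoate | COc1ccc(C(=O)O[C@H]2C[C@@]3(C)O[C@H]3C[C@@]3(C)CC[C@@](O)(C(C)C)[C@H]23)cc1 | target

**Step count and risks**

Total steps: 8. Longest linear sequence: 8 (fully linear from 1).

Steps most likely to fail:

Step 4. Three things can go wrong. Only the (E)‑dienol ether (vinyl cis to the cyclopentenyl carbon) gives the cis‑divinylcyclopropane directly; the other isomer must first epimerise thermally. The facial selectivity of CH2 transfer decides C1 and rests on a conformational argument. The hindered [3,3] shift, which forms a quaternary centre, may need more than 90 °C.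

Step 1. The β‑hydroxy aldehyde 2 can lose the tertiary OH through its enamine, can sit as a cyclic hemiketal, or can cyclise through the ketone enolate. The fallback sets out from 1 and comes back at 3, carrying the alcohol masked. Et3SiOTf/2,6‑lutidine gives the triethylsilyl ether of terpinen‑4‑ol F1. Ozonolysis gives the silyl‑protected keto aldehyde F2. Aldol condensation with dibenzylammonium trifluoroacetate gives the silyl‑protected enal F3, and Bu4NF returns 3.

Step 7. Homoallylic direction in a flexible seven‑membered ring may be slow or may not fully control the face. The fallback sets out from 13 and comes back at 16 with the order reversed. Acylation with 15 (Et3N, DMAP) gives jaeschkeanadiol 6‑(4‑methoxybenzoate) F4. Epoxidation with mCPBA/NaHCO3 then relies on steric approach anti to the angular methyl, the α‑face being the open one only if the 6α‑ester does not shield it, and gives 16 directly without passing through 14.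

Further compounds

F1 | step 1 | triethyl{[(1S)‑4‑methyl‑1‑(propan‑2‑yl)cyclohex‑3‑en‑1‑yl]oxy}silane | CC1=CC[C@](O[Si](CC)(CC)CC)(C(C)C)CC1
F2 | step 1 | (3S)‑6‑oxo‑3‑(propan‑2‑yl)‑3‑(triethylsilyloxy)heptanal | O=CC[C@](O[Si](CC)(CC)CC)(C(C)C)CCC(C)=O
F3 | step 1 | (5R)‑2‑methyl‑5‑(propan‑2‑yl)‑5‑(triethylsilyloxy)cyclopent‑1‑ene‑1‑carbaldehyde | O=CC1=C(C)CC[C@@]1(O[Si](CC)(CC)CC)C(C)C
F4 | step 7 | (1R,4R,5S,6S)‑4‑hydroxydauc‑8‑en‑6‑yl 4‑methoxybenzoate | COc1ccc(C(=O)O[C@H]2CC(C)=CC[C@@]3(C)CC[C@@](O)(C(C)C)[C@H]23)cc1
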